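**Retrosynthetic overview**
1. Amide bond: target 31 = sphingoid base 25 + (2R)-2-hydroxypentacosanoic acid 30 (docosyl Grignard + methyl (R)-glycidate).
2. C7–C8 bond and 6E alkene: acetylide alkylation of head alkyne 14 with tail iodide 21, then Na/NH3 reduction.
3. Key C4–C5 bond: reagent-controlled allylboration of the serine-derived α-silyloxy aldehyde 7 sets C4 (C2 comes from Garner aldehyde 1, C3 from a Felkin acetylide addition); the allyl group is then turned into propargyl.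
4. Rings: the trans-cyclopropane, the only ring of the target, is made first in the tail (step 10, Wadsworth–Emmons cyclopropanation of (R)-1,2-epoxyhexane). The oxazolidine comes with 1, the dioxolane is closed at step 7, and both protecting rings are opened at step 18.

Assumption: the SMILES is taken as drawn, i.e. a (2R)-2-hydroxypentacosanoyl (C25) amide of a (2S,3S,4R,6E) base carrying a trans-(S,S) cyclopropane.
Convention: numbered compounds are substrates and fragment starting materials; auxiliary reagents, including those that donate atoms, are named with SMILES on the line "Reagents that add atoms".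

**Head fragment**

Step 1
Reactants: 1 tert-butyl (4S)-4-formyl-2,2-dimethyl-1,3-oxazolidine-3-carboxylate ((S)-Garner aldehyde)
Product: 3 tert-butyl (4S)-4-[(1R)-1-hydroxyprop-2-yn-1-yl]-2,2-dimethyl-1,3-oxazolidine-3-carboxylate, via TMS-alkynol lithium alkoxide 2 (not isolated)
Conditions: ethynyltrimethylsilane, n-BuLi, THF, −78 °C; HMPA; then 1, −78 °C, 2 h; then MeOH, K2CO3, rt; NH4Cl work-up
Reagents that add atoms: ethynyltrimethylsilane C#C[Si](C)(C)C
Why: Felkin–Anh (non-chelated, HMPA) addition of the lithium acetylide to the α-amino aldehyde gives the anti (1R) carbinol (about 20:1), the future C3, and methanolysis removes the alkynyl silyl group in the same flask.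

Step 2
Reactants: 3 tert-butyl (4S)-4-[(1R)-1-hydroxyprop-2-yn-1-yl]-2,2-dimethyl-1,3-oxazolidine-3-carboxylate
Product: 4 tert-butyl (4S)-4-[(1R)-1-[(tert-butyldimethylsilyl)oxy]prop-2-yn-1-yl]-2,2-dimethyl-1,3-oxazolidine-3-carboxylate
Conditions: TBSCl, imidazole, DMF, rt
Reagents that add atoms: tert-butyldimethylsilyl chloride CC(C)(C)[Si](C)(C)Cl
Why: Standard silylation of the secondary propargylic alcohol under mild base, which leaves the Boc group, the N,O-acetal and both stereocentres untouched.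

Step 3
Reactants: 4 tert-butyl (4S)-4-[(1R)-1-[(tert-butyldimethylsilyl)oxy]prop-2-yn-1-yl]-2,2-dimethyl-1,3-oxazolidine-3-carboxylate
Product: 5 tert-butyl (4S)-4-[(1R)-1-[(tert-butyldimethylsilyl)oxy]prop-2-en-1-yl]-2,2-dimethyl-1,3-oxazolidine-3-carboxylate
Conditions: H2 (1 atm), Pd/CaCO3 poisoned with Pb(OAc)2 (Lindlar type), quinoline, EtOAc, rt
Reagents that add atoms: none
Why: Lindlar semihydrogenation of a terminal alkyne stops cleanly at the vinyl group, which is needed only as a masked formyl group.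

Step 4
Reactants: 5 tert-butyl (4S)-4-[(1R)-1-[(tert-butyldimethylsilyl)oxy]prop-2-en-1-yl]-2,2-dimethyl-1,3-oxazolidine-3-carboxylate
Product: 7 tert-butyl (4S)-4-[(1S)-1-[(tert-butyldimethylsilyl)oxy]-2-oxoethyl]-2,2-dimethyl-1,3-oxazolidine-3-carboxylate, via ozonide 6 (not isolated)
Conditions: O3, CH2Cl2, −78 °C; then PPh3, −78 °C → rt; used crude at once
Reagents that add atoms: ozone [O-][O+]=O
Why: Ozonolysis with reductive work-up cleaves the terminal alkene to the α-silyloxy aldehyde under neutral conditions that do not epimerise C3 (the descriptor changes from R to S only through CIP priorities).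

Step 5
Reactants: 7 tert-butyl (4S)-4-[(1S)-1-[(tert-butyldimethylsilyl)oxy]-2-oxoethyl]-2,2-dimethyl-1,3-oxazolidine-3-carboxylate
Product: 9 tert-butyl (4S)-4-[(1S,2R)-1-[(tert-butyldimethylsilyl)oxy]-2-hydroxypent-4-en-1-yl]-2,2-dimethyl-1,3-oxazolidine-3-carboxylate, via borinate ester 8 (not isolated)
Conditions: (+)-Ipc2BOMe (the reagent from (−)-α-pinene), allylmagnesium bromide, Et2O, 0 °C → rt; then 7, −78 °C, 3 h; then 3 M NaOH, 30% H2O2, 0 °C → rt
Reagents that add atoms: allylmagnesium bromide C=CC[Mg]Br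
Why: Brown asymmetric allylboration (carbonyl allylation through a chair Zimmerman–Traxler transition state) forms the key C4–C5 bond by delivering allyl to the Re face of the aldehyde, which sets C4 as R and is matched with the Felkin preference of the α-silyloxy aldehyde for the 3,4-anti product.

Step 6
Reactants: 9 tert-butyl (4S)-4-[(1S,2R)-1-[(tert-butyldimethylsilyl)oxy]-2-hydroxypent-4-en-1-yl]-2,2-dimethyl-1,3-oxazolidine-3-carboxylate
Product: 10 tert-butyl (4S)-4-[(1S,2R)-1,2-dihydroxypent-4-en-1-yl]-2,2-dimethyl-1,3-oxazolidine-3-carboxylate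
Conditions: TBAF, THF, 0 °C → rt
Reagents that add atoms: none
Why: Fluoride desilylation frees the C3 hydroxyl (any silyl migration to O4 during the previous work-up converges on the same diol) without touching Boc or the N,O-acetal.

Step 7
Reactants: 10 tert-butyl (4S)-4-[(1S,2R)-1,2-dihydroxypent-4-en-1-yl]-2,2-dimethyl-1,3-oxazolidine-3-carboxylate
Product: 11 tert-butyl (4S)-4-[(4S,5R)-2,2-dimethyl-5-(prop-2-en-1-yl)-1,3-dioxolan-4-yl]-2,2-dimethyl-1,3-oxazolidine-3-carboxylate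
Conditions: 2,2-dimethoxypropane, PPTS (cat.), CH2Cl2, rt
Reagents that add atoms: 2,2-dimethoxypropane COC(C)(C)OC
Why: Acid-catalysed transacetalisation locks the 3,4-anti diol as a cis-dioxolane that survives ozone, organolithium and dissolving-metal conditions and falls off with the other acid-labile groups at the end.

Step 8
Reactants: 11 tert-butyl (4S)-4-[(4S,5R)-2,2-dimethyl-5-(prop-2-en-1-yl)-1,3-dioxolan-4-yl]-2,2-dimethyl-1,3-oxazolidine-3-carboxylate
Product: 13 tert-butyl (4S)-4-[(4S,5R)-2,2-dimethyl-5-(2-oxoethyl)-1,3-dioxolan-4-yl]-2,2-dimethyl-1,3-oxazolidine-3-carboxylate, via ozonide 12 (not isolated)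
Conditions: O3, CH2Cl2, −78 °C; then PPh3, −78 °C → rt; used crude
Reagents that add atoms: ozone [O-][O+]=O
Why: Ozonolysis with reductive work-up shortens the allyl group to the C6 aldehyde, which has no α-stereocentre to lose.

Step 9
Reactants: 13 tert-butyl (4S)-4-[(4S,5R)-2,2-dimethyl-5-(2-oxoethyl)-1,3-dioxolan-4-yl]-2,2-dimethyl-1,3-oxazolidine-3-carboxylate
Product: 14 tert-butyl (4S)-4-[(4S,5R)-2,2-dimethyl-5-(prop-2-yn-1-yl)-1,3-dioxolan-4-yl]-2,2-dimethyl-1,3-oxazolidine-3-carboxylate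
Conditions: dimethyl (1-diazo-2-oxopropyl)phosphonate, K2CO3, MeOH, 0 °C → rt
Reagents that add atoms: dimethyl (1-diazo-2-oxopropyl)phosphonate COP(=O)(OC)C(=[N+]=[N-])C(C)=O
Why: Ohira–Bestmann (Seyferth–Gilbert) homologation converts the aldehyde into the terminal alkyne (adding C7) under base mild enough for a β-alkoxy aldehyde.

**Tail fragment**

Step 10
Reactants: 15 (2R)-2-butyloxirane ((R)-1,2-epoxyhexane)
Product: 16 ethyl (1S,2S)-2-butylcyclopropane-1-carboxylate
Conditions: triethyl phosphonoacetate, n-BuLi, DME, rt; then 15, 130 °C (sealed), 16 h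
Reagents that add atoms: triethyl phosphonoacetate CCOC(=O)CP(=O)(OCC)OCC
Why: In the Wadsworth–Emmons cyclopropanation the phosphonate anion opens the epoxide at CH2, phosphoryl migrates to oxygen and the ester enolate displaces the phosphate with inversion (3-exo-tet), so the R epoxide carbon becomes the S butyl-bearing ring carbon and the ester ends up trans (over 95:5).

Step 11
Reactants: 16 ethyl (1S,2S)-2-butylcyclopropane-1-carboxylate
Product: 17 [(1S,2S)-2-butylcyclopropyl]methanol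
Conditions: LiAlH4, Et2O, 0 °C; Fieser work-up
Reagents that add atoms: none
Why: Hydride reduction of the ester to the primary alcohol does not affect the ring stereocentres.

Step 12
Reactants: 17 [(1S,2S)-2-butylcyclopropyl]methanol
Product: 18 (1S,2S)-2-butylcyclopropane-1-carbaldehyde
Conditions: Dess–Martin periodinane, CH2Cl2, 0 °C → rt; used as a solution
Reagents that add atoms: none
Why: Dess–Martin oxidation gives the aldehyde under neutral conditions, and the trans isomer is also the thermodynamically preferred one, so epimerisation is not a concern.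

Step 13
Reactants: 18 (1S,2S)-2-butylcyclopropane-1-carbaldehyde
Product: 19 4-[(1S,2S)-2-butylcyclopropyl]but-3-en-1-ol (Z/E mixture)
Conditions: (3-hydroxypropyl)triphenylphosphonium bromide, LiN(SiMe3)2 (2.1 equiv), THF, 0 °C; then 18, −78 °C → rt
Reagents that add atoms: (3-hydroxypropyl)triphenylphosphonium bromide OCCC[P+](c1ccccc1)(c1ccccc1)c1ccccc1.[Br-]
Why: Wittig reaction of the γ-oxido ylide adds C8–C10 in one operation, and the alkene geometry is irrelevant because the double bond is saturated next.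

Step 14
Reactants: 19 4-[(1S,2S)-2-butylcyclopropyl]but-3-en-1-ol (Z/E mixture)
Product: 20 4-[(1S,2S)-2-butylcyclopropyl]butan-1-ol
Conditions: p-toluenesulfonohydrazide, NaOAc, DME/H2O, reflux
Reagents that add atoms: none
Why: Diimide reduction transfers H2 in a concerted manner and therefore saturates the vinylcyclopropane without the ring opening that metal-catalysed hydrogenation can cause.

Step 15
Reactants: 20 4-[(1S,2S)-2-butylcyclopropyl]butan-1-ol
Product: 21 (1S,2S)-1-butyl-2-(4-iodobutyl)cyclopropane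
Conditions: I2, PPh3, imidazole, CH2Cl2, 0 °C → rt
Reagents that add atoms: iodine II
Why: Appel iodination of the primary alcohol proceeds by SN2 four carbons away from the ring, so no cyclopropylcarbinyl rearrangement is possible.

**Fragment union and end game**

Step 16
Reactants: 14 tert-butyl (4S)-4-[(4S,5R)-2,2-dimethyl-5-(prop-2-yn-1-yl)-1,3-dioxolan-4-yl]-2,2-dimethyl-1,3-oxazolidine-3-carboxylate; 21 (1S,2S)-1-butyl-2-(4-iodobutyl)cyclopropane
Product: 23 tert-butyl (4S)-4-[(4S,5R)-5-{7-[(1S,2S)-2-butylcyclopropyl]hept-2-yn-1-yl}-2,2-dimethyl-1,3-dioxolan-4-yl]-2,2-dimethyl-1,3-oxazolidine-3-carboxylate, via lithium acetylide 22 (not isolated)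
Conditions: 14, n-BuLi (1.05 equiv), THF, −78 °C; then 21, HMPA, −78 °C → rt
Reagents that add atoms: none
Why: SN2 alkylation of the lithium acetylide with the unhindered primary iodide forms the C7–C8 bond, and the carbamate has no N–H and tolerates one equivalent of base at low temperature.

Step 17
Reactants: 23 tert-butyl (4S)-4-[(4S,5R)-5-{7-[(1S,2S)-2-butylcyclopropyl]hept-2-yn-1-yl}-2,2-dimethyl-1,3-dioxolan-4-yl]-2,2-dimethyl-1,3-oxazolidine-3-carboxylate
Product: 24 tert-butyl (4S)-4-[(4S,5R)-5-{(2E)-7-[(1S,2S)-2-butylcyclopropyl]hept-2-en-1-yl}-2,2-dimethyl-1,3-dioxolan-4-yl]-2,2-dimethyl-1,3-oxazolidine-3-carboxylate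
Conditions: Na, NH3(l)/THF, −78 → −33 °C; NH4Cl quench
Reagents that add atoms: none
Why: Dissolving-metal reduction of the internal alkyne goes through the trans vinyl radical anion and gives only the E alkene, while the non-conjugated cyclopropane, the Boc group and both acetals are inert.

Step 18
Reactants: 24 tert-butyl (4S)-4-[(4S,5R)-5-{(2E)-7-[(1S,2S)-2-butylcyclopropyl]hept-2-en-1-yl}-2,2-dimethyl-1,3-dioxolan-4-yl]-2,2-dimethyl-1,3-oxazolidine-3-carboxylate
Product: 25 (2S,3S,4R,6E)-2-amino-11-[(1S,2S)-2-butylcyclopropyl]undec-6-ene-1,3,4-triol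
Conditions: 3 M aq HCl, MeOH/THF, rt → 40 °C; then NaOH to pH 10, extraction
Reagents that add atoms: none
Why: One acidic hydrolysis removes both isopropylidene acetals and the Boc group, under conditions mild enough for the isolated alkene and the dialkylcyclopropane.

Step 19
Reactants: 26 1-bromodocosane; 27 methyl (2R)-oxirane-2-carboxylate (methyl (R)-glycidate)
Product: 29 methyl (2R)-2-hydroxypentacosanoate, via docosylmagnesium bromide 28 (not isolated)
Conditions: 26, Mg, THF, reflux; then 27, CuBr·SMe2 (10 mol%), THF, −40 → −20 °C; NH4Cl work-up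
Reagents that add atoms: none
Why: Copper-catalysed Grignard opening of the glycidic ester occurs at the terminal CH2 faster than addition to the ester, so the stereocentre of 27 is carried over unchanged as the 2R carbinol.

Step 20
Reactants: 29 methyl (2R)-2-hydroxypentacosanoate
Product: 30 (2R)-2-hydroxypentacosanoic acid
Conditions: LiOH·H2O, THF/MeOH/H2O, 50 °C; then 1 M HCl
Reagents that add atoms: water O
Why: Saponification of the methyl ester followed by acidification gives the free acid without racemising the α-hydroxy centre.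

Step 21
Reactants: 25 (2S,3S,4R,6E)-2-amino-11-[(1S,2S)-2-butylcyclopropyl]undec-6-ene-1,3,4-triol; 30 (2R)-2-hydroxypentacosanoic acid
Product: 31 (2R)-N-[(2S,3S,4R,6E)-11-[(1S,2S)-2-butylcyclopropyl]-1,3,4-trihydroxyundec-6-en-2-yl]-2-hydroxypentacosanamide
Conditions: EDC·HCl, HOBt, i-Pr2NEt, THF/CH2Cl2, rt → 40 °C; recrystallisation
Reagents that add atoms: none
Why: Carbodiimide/HOBt amide coupling is chemoselective for the primary amine over the four hydroxyl groups and does not epimerise the α-hydroxy acid.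

**Compound list**

1 | tert-butyl (4S)-4-formyl-2,2-dimethyl-1,3-oxazolidine-3-carboxylate | CC(C)(C)OC(=O)N1[C@@H](COC1(C)C)C=O | starting material
2 | lithium (1R)-1-[(4S)-3-(tert-butoxycarbonyl)-2,2-dimethyl-1,3-oxazolidin-4-yl]-3-(trimethylsilyl)prop-2-yn-1-olate | CC(C)(C)OC(=O)N1[C@@H](COC1(C)C)[C@H](O[Li])C#C[Si](C)(C)C | intermediate
3 | tert-butyl (4S)-4-[(1R)-1-hydroxyprop-2-yn-1-yl]-2,2-dimethyl-1,3-oxazolidine-3-carboxylate | CC(C)(C)OC(=O)N1[C@@H](COC1(C)C)[C@H](O)C#C | intermediate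
4 | tert-butyl (4S)-4-[(1R)-1-[(tert-butyldimethylsilyl)oxy]prop-2-yn-1-yl]-2,2-dimethyl-1,3-oxazolidine-3-carboxylate | CC(C)(C)OC(=O)N1[C@@H](COC1(C)C)[C@H](O[Si](C)(C)C(C)(C)C)C#C | intermediate
5 | tert-butyl (4S)-4-[(1R)-1-[(tert-butyldimethylsilyl)oxy]prop-2-en-1-yl]-2,2-dimethyl-1,3-oxazolidine-3-carboxylate | CC(C)(C)OC(=O)N1[C@@H](COC1(C)C)[C@H](O[Si](C)(C)C(C)(C)C)C=C | intermediate
6 | tert-butyl (4S)-4-{(S)-[(tert-butyldimethylsilyl)oxy](1,2,4-trioxolan-3-yl)methyl}-2,2-dimethyl-1,3-oxazolidine-3-carboxylate (epimers at the trioxolane carbon) | CC(C)(C)OC(=O)N1[C@@H](COC1(C)C)[C@H](O[Si](C)(C)C(C)(C)C)C2OCOO2 | intermediate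
7 | tert-butyl (4S)-4-[(1S)-1-[(tert-butyldimethylsilyl)oxy]-2-oxoethyl]-2,2-dimethyl-1,3-oxazolidine-3-carboxylate | CC(C)(C)OC(=O)N1[C@@H](COC1(C)C)[C@H](O[Si](C)(C)C(C)(C)C)C=O | intermediate
8 | tert-butyl (4S)-4-[(1S,2R)-1-[(tert-butyldimethylsilyl)oxy]-2-{[bis(isopinocampheyl)boranyl]oxy}pent-4-en-1-yl]-2,2-dimethyl-1,3-oxazolidine-3-carboxylate | CC(C)(C)OC(=O)N1[C@@H](COC1(C)C)[C@H](O[Si](C)(C)C(C)(C)C)[C@H](OB([C@H]2C[C@H]3C[C@@H]([C@@H]2C)C3(C)C)[C@H]2C[C@H]3C[C@@H]([C@@H]2C)C3(C)C)CC=C | intermediate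
9 | tert-butyl (4S)-4-[(1S,2R)-1-[(tert-butyldimethylsilyl)oxy]-2-hydroxypent-4-en-1-yl]-2,2-dimethyl-1,3-oxazolidine-3-carboxylate | CC(C)(C)OC(=O)N1[C@@H](COC1(C)C)[C@H](O[Si](C)(C)C(C)(C)C)[C@H](O)CC=C | intermediate
10 | tert-butyl (4S)-4-[(1S,2R)-1,2-dihydroxypent-4-en-1-yl]-2,2-dimethyl-1,3-oxazolidine-3-carboxylate | CC(C)(C)OC(=O)N1[C@@H](COC1(C)C)[C@H](O)[C@H](O)CC=C | intermediate
11 | tert-butyl (4S)-4-[(4S,5R)-2,2-dimethyl-5-(prop-2-en-1-yl)-1,3-dioxolan-4-yl]-2,2-dimethyl-1,3-oxazolidine-3-carboxylate | CC(C)(C)OC(=O)N1[C@@H](COC1(C)C)[C@@H]2OC(C)(C)O[C@@H]2CC=C | intermediate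
12 | tert-butyl (4S)-4-[(4S,5R)-2,2-dimethyl-5-(1,2,4-trioxolan-3-ylmethyl)-1,3-dioxolan-4-yl]-2,2-dimethyl-1,3-oxazolidine-3-carboxylate (epimers at the trioxolane carbon) | CC(C)(C)OC(=O)N1[C@@H](COC1(C)C)[C@@H]2OC(C)(C)O[C@@H]2CC3OCOO3 | intermediate
13 | tert-butyl (4S)-4-[(4S,5R)-2,2-dimethyl-5-(2-oxoethyl)-1,3-dioxolan-4-yl]-2,2-dimethyl-1,3-oxazolidine-3-carboxylate | CC(C)(C)OC(=O)N1[C@@H](COC1(C)C)[C@@H]2OC(C)(C)O[C@@H]2CC=O | intermediate
14 | tert-butyl (4S)-4-[(4S,5R)-2,2-dimethyl-5-(prop-2-yn-1-yl)-1,3-dioxolan-4-yl]-2,2-dimethyl-1,3-oxazolidine-3-carboxylate | CC(C)(C)OC(=O)N1[C@@H](COC1(C)C)[C@@H]2OC(C)(C)O[C@@H]2CC#C | intermediate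
15 | (2R)-2-butyloxirane | CCCC[C@@H]1CO1 | starting material
16 | ethyl (1S,2S)-2-butylcyclopropane-1-carboxylate | CCOC(=O)[C@H]1C[C@@H]1CCCC | intermediate
17 | [(1S,2S)-2-butylcyclopropyl]methanol | OC[C@H]1C[C@@H]1CCCC | intermediate
18 | (1S,2S)-2-butylcyclopropane-1-carbaldehyde | O=C[C@H]1C[C@@H]1CCCC | intermediate
19 | 4-[(1S,2S)-2-butylcyclopropyl]but-3-en-1-ol (Z/E mixture) | OCCC=C[C@H]1C[C@@H]1CCCC | intermediate
20 | 4-[(1S,2S)-2-butylcyclopropyl]butan-1-ol | OCCCC[C@H]1C[C@@H]1CCCC | intermediate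
21 | (1S,2S)-1-butyl-2-(4-iodobutyl)cyclopropane | ICCCC[C@H]1C[C@@H]1CCCC | intermediate
22 | lithium 3-[(4R,5S)-5-[(4S)-3-(tert-butoxycarbonyl)-2,2-dimethyl-1,3-oxazolidin-4-yl]-2,2-dimethyl-1,3-dioxolan-4-yl]prop-1-yn-1-ide | CC(C)(C)OC(=O)N1[C@@H](COC1(C)C)[C@@H]2OC(C)(C)O[C@@H]2CC#C[Li] | intermediate
23 | tert-butyl (4S)-4-[(4S,5R)-5-{7-[(1S,2S)-2-butylcyclopropyl]hept-2-yn-1-yl}-2,2-dimethyl-1,3-dioxolan-4-yl]-2,2-dimethyl-1,3-oxazolidine-3-carboxylate | CC(C)(C)OC(=O)N1[C@@H](COC1(C)C)[C@@H]2OC(C)(C)O[C@@H]2CC#CCCCC[C@H]3C[C@@H]3CCCC | intermediate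
24 | tert-butyl (4S)-4-[(4S,5R)-5-{(2E)-7-[(1S,2S)-2-butylcyclopropyl]hept-2-en-1-yl}-2,2-dimethyl-1,3-dioxolan-4-yl]-2,2-dimethyl-1,3-oxazolidine-3-carboxylate | CC(C)(C)OC(=O)N1[C@@H](COC1(C)C)[C@@H]2OC(C)(C)O[C@@H]2C/C=C/CCCC[C@H]3C[C@@H]3CCCC | intermediate
25 | (2S,3S,4R,6E)-2-amino-11-[(1S,2S)-2-butylcyclopropyl]undec-6-ene-1,3,4-triol | N[C@@H](CO)[C@H](O)[C@H](O)C/C=C/CCCC[C@H]1C[C@@H]1CCCC | intermediate
26 | 1-bromodocosane | CCCCCCCCCCCCCCCCCCCCCCBr | starting material
27 | methyl (2R)-oxirane-2-carboxylate | COC(=O)[C@H]1CO1 | starting material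
28 | docosylmagnesium bromide | CCCCCCCCCCCCCCCCCCCCCC[Mg]Br | intermediate
29 | methyl (2R)-2-hydroxypentacosanoate | CCCCCCCCCCCCCCCCCCCCCCC[C@@H](O)C(=O)OC | intermediate
30 | (2R)-2-hydroxypentacosanoic acid | CCCCCCCCCCCCCCCCCCCCCCC[C@@H](O)C(=O)O | intermediate
31 | (2R)-N-[(2S,3S,4R,6E)-11-[(1S,2S)-2-butylcyclopropyl]-1,3,4-trihydroxyundec-6-en-2-yl]-2-hydroxypentacosanamide | CCCCCCCCCCCCCCCCCCCCCCC[C@@H](O)C(=O)N[C@@H](CO)[C@H](O)[C@H](O)C/C=C/CCCC[C@H]1C[C@@H]1CCCC | target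

**Totals**
Total step count: 21. Longest linear sequence: 13 steps (steps 1–9, 16, 17, 18, 21).

**Steps most likely to fail, with fallbacks**

Step 5. The aldehyde 7 is epimerisable at C3 and crowded, so the allylboration may give a lower diastereomer ratio or yield than simple aldehydes do. The fallback builds the 3,4-diol by alkene dihydroxylation; it sets out from 1 and comes back to the route at 13. Wittig reaction of 1 with the ylide from [3-(tert-butyldimethylsilyloxy)propyl]triphenylphosphonium bromide (KN(SiMe3)2, THF, −78 °C) gives the Z-alkene tert-butyl (4R)-4-[(1Z)-4-[(tert-butyldimethylsilyl)oxy]but-1-en-1-yl]-2,2-dimethyl-1,3-oxazolidine-3-carboxylate F1. Syn-dihydroxylation (OsO4 cat., NMO, acetone/H2O) adds anti to the allylic nitrogen and, being a cis addition to a Z-alkene, gives the 3,4-erythro diol tert-butyl (4S)-4-[(1S,2R)-4-[(tert-butyldimethylsilyl)oxy]-1,2-dihydroxybutyl]-2,2-dimethyl-1,3-oxazolidine-3-carboxylate F2. 2,2-Dimethoxypropane/PPTS gives the acetonide tert-butyl (4S)-4-[(4S,5R)-5-{2-[(tert-butyldimethylsilyl)oxy]ethyl}-2,2-dimethyl-1,3-dioxolan-4-yl]-2,2-dimethyl-1,3-oxazolidine-3-carboxylate F3, TBAF gives the primary alcohol tert-butyl (4S)-4-[(4S,5R)-5-(2-hydroxyethyl)-2,2-dimethyl-1,3-dioxolan-4-yl]-2,2-dimethyl-1,3-oxazolidine-3-carboxylate F4, and Dess–Martin oxidation of F4 gives 13.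

Step 16. The acetylide alkylation of an unactivated primary iodide can stall or lose 21 by elimination, and excess base can attack the carbamate. The fallback makes the C7–C8 bond by B-alkyl Suzuki–Miyaura coupling, which delivers the E-alkene directly; it sets out from 14 (with 21) and comes back at 24, so step 17 is no longer needed. Hydrozirconation of 14 with Cp2Zr(H)Cl (THF, rt) and iodinolysis (I2, 0 °C) gives the E-vinyl iodide tert-butyl (4S)-4-[(4S,5R)-5-[(2E)-3-iodoprop-2-en-1-yl]-2,2-dimethyl-1,3-dioxolan-4-yl]-2,2-dimethyl-1,3-oxazolidine-3-carboxylate F5. Dehydroiodination of 21 (t-BuOK, THF, 0 °C → rt) gives the terminal alkene (1S,2S)-1-(but-3-en-1-yl)-2-butylcyclopropane F6. Hydroboration of F6 with 9-BBN-H (THF, rt) gives 9-{4-[(1S,2S)-2-butylcyclopropyl]butyl}-9-borabicyclo[3.3.1]nonane F7, which is coupled in the same flask with F5 (Pd(dppf)Cl2, AsPh3, Cs2CO3, DMF/THF/H2O, rt) to give 24 with retention of the E geometry.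

Step 19. The C22 Grignard reagent is poorly soluble at low temperature and may add to the ester of 27 instead of opening the epoxide. The fallback replaces the ester by an ether epoxide; it sets out from 26 (through 28) and comes back at 30, so step 20 is no longer needed. Copper-catalysed opening of (R)-benzyl glycidyl ether with 28 (CuI cat., THF, −30 → 0 °C) gives (2R)-1-(benzyloxy)pentacosan-2-ol F8. Hydrogenolysis (H2, Pd/C, EtOAc/EtOH, 40 °C) gives (2R)-pentacosane-1,2-diol F9. Selective oxidation of the primary alcohol of F9 (TEMPO cat., NaOCl cat., NaClO2, MeCN/THF/phosphate buffer pH 6.7, 40 °C) gives 30.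

**Further compounds**
F1 | step 5 | tert-butyl (4R)-4-[(1Z)-4-[(tert-butyldimethylsilyl)oxy]but-1-en-1-yl]-2,2-dimethyl-1,3-oxazolidine-3-carboxylate | CC(C)(C)OC(=O)N1[C@@H](COC1(C)C)/C=C\CCO[Si](C)(C)C(C)(C)C
F2 | step 5 | tert-butyl (4S)-4-[(1S,2R)-4-[(tert-butyldimethylsilyl)oxy]-1,2-dihydroxybutyl]-2,2-dimethyl-1,3-oxazolidine-3-carboxylate | CC(C)(C)OC(=O)N1[C@@H](COC1(C)C)[C@H](O)[C@H](O)CCO[Si](C)(C)C(C)(C)C
F3 | step 5 | tert-butyl (4S)-4-[(4S,5R)-5-{2-[(tert-butyldimethylsilyl)oxy]ethyl}-2,2-dimethyl-1,3-dioxolan-4-yl]-2,2-dimethyl-1,3-oxazolidine-3-carboxylate | CC(C)(C)OC(=O)N1[C@@H](COC1(C)C)[C@@H]2OC(C)(C)O[C@@H]2CCO[Si](C)(C)C(C)(C)C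
F4 | step 5 | tert-butyl (4S)-4-[(4S,5R)-5-(2-hydroxyethyl)-2,2-dimethyl-1,3-dioxolan-4-yl]-2,2-dimethyl-1,3-oxazolidine-3-carboxylate | CC(C)(C)OC(=O)N1[C@@H](COC1(C)C)[C@@H]2OC(C)(C)O[C@@H]2CCO
F5 | step 16 | tert-butyl (4S)-4-[(4S,5R)-5-[(2E)-3-iodoprop-2-en-1-yl]-2,2-dimethyl-1,3-dioxolan-4-yl]-2,2-dimethyl-1,3-oxazolidine-3-carboxylate | CC(C)(C)OC(=O)N1[C@@H](COC1(C)C)[C@@H]2OC(C)(C)O[C@@H]2C/C=C/I
F6 | step 16 | (1S,2S)-1-(but-3-en-1-yl)-2-butylcyclopropane | C=CCC[C@H]1C[C@@H]1CCCC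
F7 | step 16 | 9-{4-[(1S,2S)-2-butylcyclopropyl]butyl}-9-borabicyclo[3.3.1]nonane | C1CCC2CCCC1B2CCCC[C@H]3C[C@@H]3CCCC
F8 | step 19 | (2R)-1-(benzyloxy)pentacosan-2-ol | CCCCCCCCCCCCCCCCCCCCCCC[C@@H](O)COCc1ccccc1
F9 | step 19 | (2R)-pentacosane-1,2-diol | CCCCCCCCCCCCCCCCCCCCCCC[C@@H](O)CO
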